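## The problem

- Ring A of the target is a hexasubstituted benzene. C5–C8 carry four contiguous oxygens (5-OH, 6-, 7-, 8-OMe), C8a carries the ring oxygen O1 and C4a carries the C4 carbonyl, so five adjacent ring carbons bear oxygen.
- No simple benzene building block has this pattern. Routes that bring ring A in as an arene spend most of their steps oxygenating an acetophenone.
- The four oxygens at C5–C8 must be told apart. Only the one at C5, peri to the C4 carbonyl, is free, and a late selective demethylation would have to single it out among six methyl ethers.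
- Ring C needs a methoxy group at C3, so the pyranone must be made at the flavonol oxidation level. Ring B has a 2'-OMe that hinders bond formation at C2 and a 4'-OH that needs a protecting group removable in the presence of six other aryl–oxygen bonds.
- There is no stereocentre; the difficulties are regiochemistry and chemoselectivity.
- Sensitive sites: the 4-pyranone opens with hydroxide or amines and is alkylated at the carbonyl oxygen by hard electrophiles. A ring A with free 5- and 8-OH would oxidise to the 5,8-quinone.
- The enabling feature: C5, C6, C7 and C8 form a 2,3-dimethoxyhydroquinone unit whose two para oxygens differ (C5–OH, C8–OMe). The other two ring-A atoms, C4a and C8a, are a C=C bond of a 4-pyranone (ring C). These four carbons map onto the four carbons of dimethyl squarate 8, and the free OH sits on C5, next to C4a, exactly where the ketene carbon of a cyclobutenone ring expansion ends up.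

## Retrosynthesis

**15 ⇐ 14.** The 4'-O–benzyl bond is cut last. A benzyl ether survives lithium amide, methyl triflate and heat, and hydrogenolysis touches none of the methyl ethers. The forward step is a hydrogenolysis in the presence of a tetrasubstituted enone.

**14 ⇐ 11 (key).** Ring A is taken apart: the C4a–C5 bond is cut and C5 is reconnected to C8, giving the 4-(pyranon-2-yl)-4-methoxycyclobutenone 11.
- Cutting ring C instead (O1–C2, C2–C3) would leave the hexasubstituted arene untouched; this cut removes it.
- The precursor is a monocyclic pyranone joined by one bond to a four-membered ring.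
- The forward reaction opens the cyclobutenone to dienylketene 12, closes it onto pyranone C5 to give 13, and enolises. The ketene oxygen becomes the free 5-OH, the C4 methyl ether becomes 8-OMe, and the squarate methoxy groups become 6- and 7-OMe. No demethylation is needed.
- Bonding the squarate carbon to C8a rather than C4a is what puts the free hydroxyl at C5.

**11 ⇐ 7 + 8.** The C8–C8a bond (cyclobutenone C4 to pyranone C6) is cut to pyranone 7 and dimethyl squarate 8.
- A carbonyl addition is preferred over a cross-coupling to a 4-halocyclobutenone because it keeps the oxygen that becomes 8-OMe.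
- The forward step needs the C6 anion 9 of the pyranone (C2 is blocked by the aryl group), 1,2-addition to one of the two equivalent carbonyls of 8, and O-methylation of alkoxide 10.

**7 ⇐ 3 + 6.** The C2–C1' bond is cut to 2-bromo-3-methoxy-4-pyranone 3 and aryl boronate 6. A cross-coupling on a vinylogous acyl bromide places the hindered 2'-methoxyaryl group without building the pyranone around it. Both partners are one ring each.

**3 ⇐ 2 ⇐ 1 and 6 ⇐ 5 ⇐ 4.** The C2–Br and O–Me bonds of 3 go back through 2 to commercial 3-hydroxy-4H-pyran-4-one 1, whose enolic OH directs bromination to C2. Boronate 6 comes from commercial 4-bromo-3-methoxyphenol 4 by benzylation (5) and borylation.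

## Roads not taken

**Alternative 1:** The most obvious route cuts ring C at O1–C2 and C2–C3.
- Forward: aldol condensation of 2'-hydroxy-3',4',5',6'-tetramethoxyacetophenone A1 with 4-benzyloxy-2-methoxybenzaldehyde gives chalcone A2. Algar–Flynn–Oyamada oxidation gives flavonol A3, followed by 3-O-methylation, 5-O-demethylation and debenzylation.
- A1 already holds the whole ring-A problem and needs a multistep oxygenation of a trimethoxyphenol.
- The 6'-methoxy group of A2 twists the enone and favours 5-exo attack, which leads to aurone A4 rather than A3.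
- The end game must cleave one of six methyl ethers. The chosen plan builds ring A with the 5-OH already free.

**Alternative 2:** Late oxygenation of ring A, cutting the C6–O and C8–O bonds.
- Forward: a phloroglucinol-derived flavone, 5,7-dihydroxy-3-methoxy compound A5, is dibrominated to A6. Copper-mediated double methoxylation and 7-O-methylation follow.
- Ring B is a resorcinol diether, as electron-rich as ring A, so bromination at C3' and C5' competes.
- Two substitutions on a hindered, chelating dibromide are needed, and A5 itself requires a full flavonol synthesis first.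
- The chosen plan brings all four oxygens in with one reagent.

**Alternative 3:** The same squarate ring expansion with the opposite orientation, the squarate carbon bonded to C4a.
- Forward: 5-iodopyranone A7 is metallated and added to 8, the adduct is methylated to cyclobutenone A8, and thermolysis closes onto the pyranone carbon next to O1.
- The product is the 8-hydroxy-5-methoxy isomer A9: the free hydroxyl is at the wrong end, so a methylation and a peri-demethylation are added.
- Iodination at pyranone C5 also competes with iodination of ring B.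
- The chosen orientation uses the C–H next to the ring oxygen and delivers the 5-OH directly.

Key step: step 7

## Route

Remark: 11 and the transient 13 each hold one stereocentre, formed racemic and lost on aromatisation; the target is achiral.

Step 1
Reactants: 1 3-hydroxy-4H-pyran-4-one (pyromeconic acid)
Product: 2 2-bromo-3-hydroxy-4H-pyran-4-one
Conditions: NBS, MeCN, 0 °C to rt
Reagents that add atoms: N-bromosuccinimide, O=C1CCC(=O)N1Br
Why: Electrophilic bromination of the enolic 3-hydroxy-4-pyranone should occur at C2, the only carbon ortho to the hydroxyl and next to the ring oxygen; this is the position at which kojic acid and related hydroxypyranones are halogenated and hydroxyalkylated.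

Step 2
Reactants: 2 2-bromo-3-hydroxy-4H-pyran-4-one
Product: 3 2-bromo-3-methoxy-4H-pyran-4-one
Conditions: MeI, K2CO3, acetone, 40 °C
Reagents that add atoms: iodomethane, CI
Why: Williamson O-methylation of the acidic enolic hydroxyl; the mild, non-nucleophilic base should leave the vinylogous acyl bromide at C2 intact.

Step 3
Reactants: 4 4-bromo-3-methoxyphenol
Product: 5 4-(benzyloxy)-1-bromo-2-methoxybenzene
Conditions: BnBr, K2CO3, DMF, rt
Reagents that add atoms: benzyl bromide, BrCc1ccccc1
Why: Williamson benzylation of the phenol; the benzyl ether masks the future 4'-OH through the base, alkylation and heating steps and is removed by hydrogenolysis at the end.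

Step 4
Reactants: 5 4-(benzyloxy)-1-bromo-2-methoxybenzene
Product: 6 2-[4-(benzyloxy)-2-methoxyphenyl]-4,4,5,5-tetramethyl-1,3,2-dioxaborolane
Conditions: B2pin2, Pd(dppf)Cl2 (cat.), KOAc, dioxane, 90 °C
Reagents that add atoms: bis(pinacolato)diboron, CC1(C)OB(OC1(C)C)B1OC(C)(C)C(C)(C)O1
Why: Miyaura borylation of an aryl bromide; the weak base KOAc should prevent coupling of the product with unreacted 5, and both ethers are inert.

Step 5
Reactants: 3 2-bromo-3-methoxy-4H-pyran-4-one; 6 2-[4-(benzyloxy)-2-methoxyphenyl]-4,4,5,5-tetramethyl-1,3,2-dioxaborolane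
Product: 7 2-[4-(benzyloxy)-2-methoxyphenyl]-3-methoxy-4H-pyran-4-one
Conditions: Pd(dppf)Cl2 (cat.), K3PO4, dioxane/H2O (10:1), 80 °C
Reagents that add atoms: none
Why: Suzuki–Miyaura coupling; the C2–Br bond is that of a β-bromoenone and should add readily to zerovalent palladium, and phosphate with little water limits hydrolytic opening of the pyranone.

Step 6
Reactants: 7 2-[4-(benzyloxy)-2-methoxyphenyl]-3-methoxy-4H-pyran-4-one; 8 3,4-dimethoxycyclobut-3-ene-1,2-dione (dimethyl squarate)
Product: 11 4-[6-(4-benzyloxy-2-methoxyphenyl)-5-methoxy-4-oxo-4H-pyran-2-yl]-2,3,4-trimethoxycyclobut-2-en-1-one (racemic), via lithiated pyranone 9 (not isolated), via lithium alkoxide 10 (not isolated)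
Conditions: LiTMP (from TMPH, n-BuLi), THF, −78 °C, inverse addition of 7; then 8, −78 °C; then MeOTf, −78 to −20 °C; aq. NaHCO3
Reagents that add atoms: methyl trifluoromethanesulfonate, COS(=O)(=O)C(F)(F)F
Why: The hindered amide should remove the C6–H, the only hydrogen next to the ring oxygen (C2 is blocked), as in the C2 lithiation of 3-substituted chromones. The vinyllithium adds 1,2 to one of the two equivalent carbonyls of the squarate, as aryl- and alkenyllithiums do, and trapping the alkoxide with MeOTf fixes the oxygen that becomes 8-OMe. The new quaternary centre is racemic and is lost in step 7.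

Step 7
Reactants: 11 4-[6-(4-benzyloxy-2-methoxyphenyl)-5-methoxy-4-oxo-4H-pyran-2-yl]-2,3,4-trimethoxycyclobut-2-en-1-one
Product: 14 2-[4-(benzyloxy)-2-methoxyphenyl]-5-hydroxy-3,6,7,8-tetramethoxy-4H-chromen-4-one, via dienylketene 12 (not isolated), via cyclohexadienone 13 (not isolated)
Conditions: degassed toluene (0.02 M), 110 °C, Ar
Reagents that add atoms: none
Why: Heating opens the cyclobutenone by conrotatory four-electron electrocyclic cleavage of its C1–C4 bond; the donor methoxy group at C4 rotates outward, so the pyranonyl group ends cis to the ketene in dienylketene 12. The ketene carbon and pyranone C5 are the termini of a hexatriene, and thermal disrotatory six-electron electrocyclisation forms the C5–C4a bond and closes ring A as cyclohexadienone 13. In 13 the only sp3 carbon (C4a) lies between two carbonyls, so enolisation gives the aromatic ring with the 5-OH hydrogen-bonded to the C4 carbonyl; aromatisation and release of ring strain drive the sequence. The closest known reaction is the thermal ring expansion of 4-aryl- and 4-alkenyl-4-alkoxycyclobutenones to 4-alkoxyphenols (Moore rearrangement), which includes alkenyl groups that are cyclic enol ethers. No stereocentre survives: the quaternary carbon of 11 becomes aromatic C8 and C4a of 13 is planarised. The step needs outward rotation of the methoxy group, which the known torquoselectivity of donor substituents secures, and closure on carbon, which is the only choice because the other neighbour of the attachment carbon is the ring oxygen. The methyl ether blocks the furanone and quinone pathways open to free carbinols and decides that the ketene oxygen becomes 5-OH and the ether oxygen 8-OMe. High dilution keeps the ketene from bimolecular capture.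

Step 8
Reactants: 14 2-[4-(benzyloxy)-2-methoxyphenyl]-5-hydroxy-3,6,7,8-tetramethoxy-4H-chromen-4-one
Product: 15 5,4'-dihydroxy-3,6,7,8,2'-pentamethoxyflavone
Conditions: H2 (1 atm), Pd/C, EtOAc/MeOH, rt
Reagents that add atoms: none
Why: Hydrogenolysis of the benzyl aryl ether; the tetrasubstituted C2=C3 bond of the flavone and the aryl methyl ethers should not react at ambient pressure and temperature.

## Compound list

1 | 3-hydroxy-4H-pyran-4-one (pyromeconic acid) | O=c1ccocc1O | starting material
2 | 2-bromo-3-hydroxy-4H-pyran-4-one | O=c1ccoc(Br)c1O | intermediate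
3 | 2-bromo-3-methoxy-4H-pyran-4-one | COc1c(Br)occc1=O | intermediate
4 | 4-bromo-3-methoxyphenol | COc1cc(O)ccc1Br | starting material
5 | 4-(benzyloxy)-1-bromo-2-methoxybenzene | COc1cc(OCc2ccccc2)ccc1Br | intermediate
6 | 2-[4-(benzyloxy)-2-methoxyphenyl]-4,4,5,5-tetramethyl-1,3,2-dioxaborolane | COc1cc(OCc2ccccc2)ccc1B1OC(C)(C)C(C)(C)O1 | intermediate
7 | 2-[4-(benzyloxy)-2-methoxyphenyl]-3-methoxy-4H-pyran-4-one | COc1cc(OCc2ccccc2)ccc1-c1occc(=O)c1OC | intermediate
8 | 3,4-dimethoxycyclobut-3-ene-1,2-dione (dimethyl squarate) | COC1=C(OC)C(=O)C1=O | starting material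
9 | [6-(4-benzyloxy-2-methoxyphenyl)-5-methoxy-4-oxo-4H-pyran-2-yl]lithium | [Li]c1cc(=O)c(OC)c(-c2ccc(OCc3ccccc3)cc2OC)o1 | intermediate
10 | lithium alkoxide of the 1,2-adduct of 9 to 8 (racemic) | [Li]OC1(C(OC)=C(OC)C1=O)c1cc(=O)c(OC)c(-c2ccc(OCc3ccccc3)cc2OC)o1 | intermediate
11 | 4-[6-(4-benzyloxy-2-methoxyphenyl)-5-methoxy-4-oxo-4H-pyran-2-yl]-2,3,4-trimethoxycyclobut-2-en-1-one (racemic) | COC1(C(OC)=C(OC)C1=O)c1cc(=O)c(OC)c(-c2ccc(OCc3ccccc3)cc2OC)o1 | intermediate
12 | (Z)-dienylketene: 2,3,4-trimethoxy-4-(pyranon-2-yl)buta-1,3-dien-1-one, pyranonyl group cis to the ketene | O=C=C(OC)/C(OC)=C(/OC)c1cc(=O)c(OC)c(-c2ccc(OCc3ccccc3)cc2OC)o1 | intermediate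
13 | 2-[4-(benzyloxy)-2-methoxyphenyl]-3,6,7,8-tetramethoxy-4aH-chromene-4,5-dione (racemic) | COC1=C(OC)C(=O)C2C(=O)C(OC)=C(c3ccc(OCc4ccccc4)cc3OC)OC2=C1OC | intermediate
14 | 2-[4-(benzyloxy)-2-methoxyphenyl]-5-hydroxy-3,6,7,8-tetramethoxy-4H-chromen-4-one | COc1cc(OCc2ccccc2)ccc1-c1oc2c(OC)c(OC)c(OC)c(O)c2c(=O)c1OC | intermediate
15 | 5,4'-dihydroxy-3,6,7,8,2'-pentamethoxyflavone | COc1cc(O)ccc1-c1oc2c(OC)c(OC)c(OC)c(O)c2c(=O)c1OC | target

## Step count and risks

Total step count: 8. Longest linear sequence: 6 steps (1 → 2 → 3 → 7 → 11 → 14 → 15; the branch 4 → 5 → 6 joins at step 5).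

**Step 7 (key).**
- Risk: at the temperature needed for ring opening, ionisation or loss of the tertiary allylic methoxy group, or bimolecular capture of the dienylketene, may compete with closure onto pyranone C5. That carbon belongs to a less electron-rich alkene than the enol ethers and arenes usually used in this ring expansion.
- Fallback: it sets out from alkoxide 10, which is quenched with aqueous NH4Cl instead of MeOTf to give the free carbinol 4-hydroxy-2,3-dimethoxy-4-(pyranon-2-yl)cyclobut-2-en-1-one F5. Heating F5 in degassed toluene should give the hydroquinone 2-[4-(benzyloxy)-2-methoxyphenyl]-5,8-dihydroxy-3,6,7-trimethoxy-4H-chromen-4-one F6 by the same opening and closure, without a labile methyl ether. Without exposure to air, one equivalent of Me2SO4 with K2CO3 in acetone should methylate only the 8-OH, because the 5-OH is chelated to the C4 carbonyl. The route is rejoined at 14.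

**Step 6.**
- Risk: carbonyl-directed deprotonation at C5 in place of C6, conjugate addition of 9 to not yet metallated 7, and O-methylation of the pyranone carbonyl by MeOTf once the alkoxide is consumed.
- Fallback: it sets out from 7. Zincation with TMPZnCl·LiCl in THF at 25 °C should take the thermodynamically most acidic C6–H and give the pyranonylzinc chloride F1. Iodine converts F1 into 2-[4-(benzyloxy)-2-methoxyphenyl]-6-iodo-3-methoxy-4H-pyran-4-one F2, whose regiochemistry can be checked. Iodine–magnesium exchange with iPrMgCl·LiCl at −40 °C gives the less basic pyranonylmagnesium chloride F3. F3 adds to 8 to give the chloromagnesium alkoxide F4, which is methylated with MeOTf. The route is rejoined at 11.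

**Step 5.**
- Risk: hydrolytic opening or substitution of bromopyranone 3 by the aqueous base, and protodeboronation of the electron-rich, ortho-substituted boronate 6.
- Fallback: the polarity of the coupling is reversed; it sets out from 1. O-methylation (MeI, K2CO3) gives 3-methoxy-4H-pyran-4-one F7. Zincation with TMPZnCl·LiCl at C2, flanked by the ring oxygen and the methoxy group, should give (3-methoxy-4-oxo-4H-pyran-2-yl)zinc chloride F8. Base-free Negishi coupling of F8 with bromide 5 (Pd(OAc)2, SPhos, THF, 50 °C) rejoins the route at 7. This path also makes steps 1, 2 and 4 unnecessary.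

**Step 8.**
- Risk: slow hydrogenolysis through binding of the chelating 5-hydroxy-4-ketone to the catalyst, or partial saturation of the C2=C3 bond on forcing.
- Fallback: it sets out from 14 and reaches 15 by Lewis-acid cleavage of the benzyl ether with BCl3 and pentamethylbenzene as cation scavenger in CH2Cl2 at −78 °C. The methyl ethers should survive at this temperature. No new compound is made.

## Further compounds

F1 | step 6 | [6-(4-benzyloxy-2-methoxyphenyl)-5-methoxy-4-oxo-4H-pyran-2-yl]zinc chloride | Cl[Zn]c1cc(=O)c(OC)c(-c2ccc(OCc3ccccc3)cc2OC)o1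
F2 | step 6 | 2-[4-(benzyloxy)-2-methoxyphenyl]-6-iodo-3-methoxy-4H-pyran-4-one | Ic1cc(=O)c(OC)c(-c2ccc(OCc3ccccc3)cc2OC)o1
F3 | step 6 | [6-(4-benzyloxy-2-methoxyphenyl)-5-methoxy-4-oxo-4H-pyran-2-yl]magnesium chloride | Cl[Mg]c1cc(=O)c(OC)c(-c2ccc(OCc3ccccc3)cc2OC)o1
F4 | step 6 | chloromagnesium alkoxide of the 1,2-adduct of F3 to 8 (racemic) | Cl[Mg]OC1(C(OC)=C(OC)C1=O)c1cc(=O)c(OC)c(-c2ccc(OCc3ccccc3)cc2OC)o1
F5 | step 7 | 4-[6-(4-benzyloxy-2-methoxyphenyl)-5-methoxy-4-oxo-4H-pyran-2-yl]-4-hydroxy-2,3-dimethoxycyclobut-2-en-1-one (racemic) | OC1(C(OC)=C(OC)C1=O)c1cc(=O)c(OC)c(-c2ccc(OCc3ccccc3)cc2OC)o1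
F6 | step 7 | 2-[4-(benzyloxy)-2-methoxyphenyl]-5,8-dihydroxy-3,6,7-trimethoxy-4H-chromen-4-one | COc1cc(OCc2ccccc2)ccc1-c1oc2c(O)c(OC)c(OC)c(O)c2c(=O)c1OC
F7 | step 5 | 3-methoxy-4H-pyran-4-one | COc1coccc1=O
F8 | step 5 | (3-methoxy-4-oxo-4H-pyran-2-yl)zinc chloride | COc1c([Zn]Cl)occc1=O
F0 | step 8 | none | none
A1 | alternative 1 | 1-(2-hydroxy-3,4,5,6-tetramethoxyphenyl)ethanone | CC(=O)c1c(O)c(OC)c(OC)c(OC)c1OC
A2 | alternative 1 | (E)-3-[4-(benzyloxy)-2-methoxyphenyl]-1-(2-hydroxy-3,4,5,6-tetramethoxyphenyl)prop-2-en-1-one | COc1cc(OCc2ccccc2)ccc1/C=C/C(=O)c1c(O)c(OC)c(OC)c(OC)c1OC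
A3 | alternative 1 | 2-[4-(benzyloxy)-2-methoxyphenyl]-3-hydroxy-5,6,7,8-tetramethoxy-4H-chromen-4-one | COc1cc(OCc2ccccc2)ccc1-c1oc2c(OC)c(OC)c(OC)c(OC)c2c(=O)c1O
A4 | alternative 1 | (Z)-2-[4-(benzyloxy)-2-methoxybenzylidene]-4,5,6,7-tetramethoxybenzofuran-3(2H)-one | COc1cc(OCc2ccccc2)ccc1/C=C1\Oc2c(OC)c(OC)c(OC)c(OC)c2C1=O
A5 | alternative 2 | 2-[4-(benzyloxy)-2-methoxyphenyl]-5,7-dihydroxy-3-methoxy-4H-chromen-4-one | COc1cc(OCc2ccccc2)ccc1-c1oc2cc(O)cc(O)c2c(=O)c1OC
A6 | alternative 2 | 2-[4-(benzyloxy)-2-methoxyphenyl]-6,8-dibromo-5,7-dihydroxy-3-methoxy-4H-chromen-4-one | COc1cc(OCc2ccccc2)ccc1-c1oc2c(Br)c(O)c(Br)c(O)c2c(=O)c1OC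
A7 | alternative 3 | 2-[4-(benzyloxy)-2-methoxyphenyl]-5-iodo-3-methoxy-4H-pyran-4-one | COc1cc(OCc2ccccc2)ccc1-c1occ(I)c(=O)c1OC
A8 | alternative 3 | 4-[6-(4-benzyloxy-2-methoxyphenyl)-5-methoxy-4-oxo-4H-pyran-3-yl]-2,3,4-trimethoxycyclobut-2-en-1-one (racemic) | COC1(C(OC)=C(OC)C1=O)c1coc(-c2ccc(OCc3ccccc3)cc2OC)c(OC)c1=O
A9 | alternative 3 | 2-[4-(benzyloxy)-2-methoxyphenyl]-8-hydroxy-3,5,6,7-tetramethoxy-4H-chromen-4-one | COc1cc(OCc2ccccc2)ccc1-c1oc2c(O)c(OC)c(OC)c(OC)c2c(=O)c1OC
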